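The constants are hidden, so I read one from the runs: the reagent clock.

| flask | substrate | reagent | initiator | radical scavenger | remark | time |
|---|---|---|---|---|---|---|
| ochre | 8.7 mM | 10.4 mM | 0.65 mM | 5.8 µM | run made earlier |  |
| teal | 20 mM | 10.4 mM | 0.65 mM | 5.8 µM | run made earlier |  |
| grey | 13 mM | 10.4 mM | 0.98 mM | 5.8 µM | run made earlier |  |
| flask | 13 mM | 10.4 mM | 0.65 mM | 5.8 µM |  | 2.5 min |

| run | time / s | target / % | substrate / % |
|---|---|---|---|
| ochre | 10.0 | 5.2 | 94.3 |
| ochre | 20.0 | 15.2 | 85.4 |
| ochre | 30.0 | 22.6 | 77.5 |
| ochre | 50.0 | 37.6 | 61.8 |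
| ochre | 80.0 | 54.9 | 43.1 |
| ochre | 90.0 | 60.7 | 38.6 |
| ochre | 120 | 72.5 | 25.7 |
| teal | 15.0 | 4.7 | 96.0 |
| teal | 30.0 | 10.0 | 90.2 |
| teal | 50.0 | 16.7 | 82.7 |
| teal | 60.0 | 19.5 | 80.4 |
| teal | 80.0 | 24.2 | 75.4 |
| teal | 90.0 | 26.3 | 73.0 |
| teal | 120 | 31.5 | 67.7 |
| grey | 25.0 | 16.1 | 83.5 |
| grey | 50.0 | 30.7 | 68.5 |
| grey | 80.0 | 43.4 | 55.1 |
| grey | 90.0 | 47.1 | 51.5 |
| grey | 120 | 54.7 | 42.9 |

(readings scatter by 0.3 percentage points)

- percent here means substrate units held: one ended chains A counts as two
- steps thought possible: initiator -> 2 initiating radical; substrate + initiating radical -> capped initiator + first chain carrier; reagent + first chain carrier -> target + second chain carrier; substrate + second chain carrier -> by-product + first chain carrier; 2 first chain carrier -> ended chains A; first chain carrier + radical scavenger -> ended chains B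

- target present at 2.5 min, in percent of the substrate charged
- substrate present at 2.5 min, in percent of the substrate charged

At 120 s the ochre run holds 6.31 mM of target and the teal run 6.30 mM, although they were charged with 8.7 mM and 20 mM of substrate. So I treat reagent loss as pseudo-first-order and independent of substrate. Each target made costs one reagent, so the reagent left is its charge minus the target.

The reagent clock, ln(reagent charged / reagent left) divided by time, reads 0.00777 s⁻¹ from that ochre reading. At 50.0 s the same reckoning gives 0.00755 s⁻¹, a small drift that I do not extend. Carried to 2.5 min, the clock gives 55.1% target in the flask.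

The second way starts from the grey run. If first chain carrier is made from initiator and ended in pairs, the clock goes, other charges held, as the root of the initiator charge. The grey clock, 0.00959 s⁻¹, then scales to 0.00781 s⁻¹ for the flask, which gives 55.2% target. The two ways differ by 0.10 percentage points, less than the scatter of one reading, so I keep the first.

Substrate follows target one for one, plus a small excess. In the ochre run that excess reads 0.157 mM at 120 s. Growing it in proportion to time leaves 43.4% substrate in the flask.

The forecast gives 54.8% target and 43.6% substrate, on the ground that “the rate is essentially zero order in substrate”.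

The flask gives 55.4% target and 43.2% substrate.

    initiator → 2 initiating radical (k = 0.00101 s⁻¹)
    substrate + initiating radical → capped initiator + first chain carrier (k = 1.08 × 10⁵ M⁻¹ s⁻¹)
    reagent + first chain carrier → target + second chain carrier (k = 11400 M⁻¹ s⁻¹)
    substrate + second chain carrier → by-product + first chain carrier (k = 11100 M⁻¹ s⁻¹)
    2 first chain carrier → ended chains A (k = 1.20 × 10⁶ M⁻¹ s⁻¹)
    first chain carrier + radical scavenger → ended chains B (k = 8.47 × 10⁶ M⁻¹ s⁻¹)

In the flask, first chain carrier stands at 0.00565% at 0.250 min and 0.00528% at 2.50 min, with 85.9% of the initiator left. For the neighbour flask, charged with 1.1 mM of initiator, the root scales the clock to 0.0101 s⁻¹. That predicts 22.0% of the reagent left and 62.4% target at 2.5 min. The neighbour flask gives 21.1% of its reagent and 63.1% target.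

(The earlier runs and the new flask were generated by integration from invented constants; scatter was added.)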